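**Retrosynthetic overview**
1. The target comes from its penta-O-benzyl ether. Hydrogenolysis is done only after both stereocentres are in place.
2. The penta-O-benzyl bisflavanone comes from a fully acyclic bis(2'-hydroxychalcone) by cutting both O1–C2 bonds at once. One catalyst-controlled twofold oxa-Michael addition closes ring C of unit 1 and ring C of unit 2 and sets both 2S centres.
3. The bis-chalcone comes from a Claisen–Schmidt condensation of a formyl-bearing chalcone (unit 2) with 2,4-bis(benzyloxy)-6-hydroxyacetophenone (ring A of unit 1).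
4. The formyl chalcone comes from SNAr diaryl ether formation with 4-fluorobenzaldehyde on a 3'-hydroxychalcone. That chalcone is built from 4-benzyloxybenzaldehyde and an Elbs para-hydroxylated copy of the same acetophenone. The only free cyclising OH sits para to the ether oxygen, which fixes the 6-aryloxy (not 8-aryloxy) pattern.
5. Ring order: the four benzene rings are bought, and the two pyranone rings are made last and together.

Assumption: the quinidine-derived thiourea is taken to give the 2S sense with these chalcones; the sense is read from the circular dichroism of the cyclised product (2S-flavanones: negative band near 290 nm, positive band near 330 nm), and the equally available quinine-derived pseudoenantiomer, N-[3,5-bis(trifluoromethyl)phenyl]-N'-[(8α,9S)-6'-methoxycinchonan-9-yl]thiourea, takes its place if the sign is opposite.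

**Step 1**
Reactants: 1 2,4,6-trihydroxyacetophenone
Product: 2 1-[2,4-bis(benzyloxy)-6-hydroxyphenyl]ethanone
Conditions: BnBr (2.1 equiv), K2CO3 (2.2 equiv), DMF, 25 to 60 °C, 4 h
Reagents that add atoms: benzyl bromide, BrCc1ccccc1
Why: Williamson etherification stops after two benzylations because the remaining ortho-OH is hydrogen-bonded to the acetyl carbonyl and is the least nucleophilic oxygen; no stereocentre is formed.

**Step 2**
Reactants: 2 1-[2,4-bis(benzyloxy)-6-hydroxyphenyl]ethanone
Product: 4 1-[2,4-bis(benzyloxy)-3,6-dihydroxyphenyl]ethanone, via potassium aryl sulfate 3 (not isolated)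
Conditions: K2S2O8 (1.1 equiv), aq KOH, pyridine, 5 to 20 °C, Ar, 24 h; recover unreacted 2 at pH 5; then aq HCl, 85 °C, 30 min
Reagents that add atoms: potassium peroxodisulfate, [K+].[K+].[O-]S(=O)(=O)OOS(=O)(=O)[O-]
Why: In the Elbs persulfate oxidation the phenolate attacks the peroxide oxygen through the carbon para to O− (C3, between the two benzyloxy groups), and acid hydrolysis of the aryl sulfate frees the new OH exactly where the diaryl ether oxygen of the target must sit; no stereocentre is formed.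

**Step 3**
Reactants: 4 1-[2,4-bis(benzyloxy)-3,6-dihydroxyphenyl]ethanone; 5 4-(benzyloxy)benzaldehyde
Product: 6 (2E)-1-[2,4-bis(benzyloxy)-3,6-dihydroxyphenyl]-3-[4-(benzyloxy)phenyl]prop-2-en-1-one
Conditions: LiN(SiMe3)2 (4.2 equiv), THF, -78 to 25 °C, Ar, 16 h; then cold dil. aq HCl
Reagents that add atoms: none
Why: This Claisen–Schmidt aldol condensation runs on the lithium trianion (two phenoxides plus enolate) in an aprotic, oxygen-free medium, which keeps the hydroquinone from being oxidised, and E1cB loss of the aldolate oxygen gives the thermodynamic E-enone; no stereocentre is formed.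

**Step 4**
Reactants: 6 (2E)-1-[2,4-bis(benzyloxy)-3,6-dihydroxyphenyl]-3-[4-(benzyloxy)phenyl]prop-2-en-1-one; 7 4-fluorobenzaldehyde
Product: 8 4-{2,6-bis(benzyloxy)-3-[(2E)-3-(4-benzyloxyphenyl)prop-2-enoyl]-4-hydroxyphenoxy}benzaldehyde
Conditions: 7 (1.15 equiv), K2CO3 (2.5 equiv), dry DMF, 4 Å sieves, 90 °C, Ar, 12 h
Reagents that add atoms: none
Why: In this SNAr addition–elimination on the para-formyl-activated fluoride, the non-chelated 3-phenoxide reacts in preference to the carbonyl-conjugated, hydrogen-bonded 6-phenoxide, and any material that closes reversibly to racemic flavanone here is re-opened by the KOH of the next step; no stereocentre is retained.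

**Step 5**
Reactants: 8 4-{2,6-bis(benzyloxy)-3-[(2E)-3-(4-benzyloxyphenyl)prop-2-enoyl]-4-hydroxyphenoxy}benzaldehyde; 2 1-[2,4-bis(benzyloxy)-6-hydroxyphenyl]ethanone
Product: 9 (2E)-1-[2,4-bis(benzyloxy)-6-hydroxyphenyl]-3-[4-(2,6-bis(benzyloxy)-3-[(2E)-3-(4-benzyloxyphenyl)prop-2-enoyl]-4-hydroxyphenoxy)phenyl]prop-2-en-1-one
Conditions: 2 (1.1 equiv), KOH (50% aq, 12 equiv), EtOH/THF 1:1, 25 °C, Ar, 48 h; then cold dil. aq HCl to pH 5
Reagents that add atoms: none
Why: In this Claisen–Schmidt condensation 8 carries no enolisable methyl ketone and 2 carries no aldehyde, so only the cross product can form, and strong base holds both 2'-hydroxychalcone units open as their phenolates until the cold, mild acidification; no stereocentre is formed.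

**Step 6**
Reactants: 9 (2E)-1-[2,4-bis(benzyloxy)-6-hydroxyphenyl]-3-[4-(2,6-bis(benzyloxy)-3-[(2E)-3-(4-benzyloxyphenyl)prop-2-enoyl]-4-hydroxyphenoxy)phenyl]prop-2-en-1-one
Product: 12 (2S)-5,7-bis(benzyloxy)-2-[4-({(2S)-5,7-bis(benzyloxy)-2-[4-(benzyloxy)phenyl]-4-oxochroman-6-yl}oxy)phenyl]chroman-4-one, via unit-1-closed monoflavanone 10 (not isolated), via unit-2-closed monoflavanone 11 (not isolated)
Conditions: N-[3,5-bis(trifluoromethyl)phenyl]-N'-[(9R)-6'-methoxycinchonan-9-yl]thiourea (20 mol%), toluene (0.05 mol/L), 25 °C, about 72 h, stopped at full conversion by HPLC; silica plug, then recrystallisation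
Reagents that add atoms: none
Why: Proposed new method: this is a twofold enantioselective 6-endo-trig intramolecular oxa-Michael addition in which the quinuclidine nitrogen deprotonates each chelated 2'-phenol while the thiourea N–H pair binds the enone carbonyl, so the ion-paired phenoxide is delivered to the Si face of each C-beta and each C2 is set as S under catalyst control, independently of the remote second unit; the 6'-benzyloxy groups twist the aryl ketones out of conjugation, which speeds closure and pushes the chalcone/flavanone equilibrium far to the closed side, and because two centres are set independently the mirror image is statistically depleted (95:5 per ring gives S,S to R,R of about 360:1), the error ending up in the S,R and R,S diastereomers that are removed by crystallisation or HPLC; the closest known reaction types are cinchona-alkaloid- and cinchona-thiourea-catalysed cyclisation of single ortho-enoylphenols, 2'-hydroxychalcones and their alpha-tert-butoxycarbonyl analogues to chromanones and flavanones.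

**Step 7**
Reactants: 12 (2S)-5,7-bis(benzyloxy)-2-[4-({(2S)-5,7-bis(benzyloxy)-2-[4-(benzyloxy)phenyl]-4-oxochroman-6-yl}oxy)phenyl]chroman-4-one
Product: 13 (2S)-5,7-dihydroxy-2-[4-({(2S)-5,7-dihydroxy-2-(4-hydroxyphenyl)-4-oxochroman-6-yl}oxy)phenyl]chroman-4-one
Conditions: H2 (1 atm), 10 wt% Pd/C, EtOAc/MeOH 1:1 with 1% AcOH, 25 °C, about 3 h, stopped after uptake of 5 equiv H2
Reagents that add atoms: none
Why: Catalytic hydrogenolysis removes all five benzyl ethers under neutral to faintly acidic conditions, so the base-triggered retro-oxa-Michael racemisation of 5-hydroxyflavanones cannot start, while the diaryl ether, the vinylogous-ester-like ketones and both 2S centres are left untouched.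

**Compound list**
1 | 2,4,6-trihydroxyacetophenone (phloroacetophenone) | CC(=O)c1c(O)cc(O)cc1O | starting material
2 | 1-[2,4-bis(benzyloxy)-6-hydroxyphenyl]ethanone | CC(=O)c1c(O)cc(OCc2ccccc2)cc1OCc1ccccc1 | intermediate
3 | potassium 3-acetyl-2,6-bis(benzyloxy)-4-hydroxyphenyl sulfate (not isolated) | CC(=O)c1c(O)cc(OCc2ccccc2)c(OS(=O)(=O)[O-])c1OCc1ccccc1.[K+] | intermediate
4 | 1-[2,4-bis(benzyloxy)-3,6-dihydroxyphenyl]ethanone | CC(=O)c1c(O)cc(OCc2ccccc2)c(O)c1OCc1ccccc1 | intermediate
5 | 4-(benzyloxy)benzaldehyde | O=Cc1ccc(OCc2ccccc2)cc1 | starting material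
6 | (2E)-1-[2,4-bis(benzyloxy)-3,6-dihydroxyphenyl]-3-[4-(benzyloxy)phenyl]prop-2-en-1-one | O=C(/C=C/c1ccc(OCc2ccccc2)cc1)c1c(O)cc(OCc2ccccc2)c(O)c1OCc1ccccc1 | intermediate
7 | 4-fluorobenzaldehyde | O=Cc1ccc(F)cc1 | starting material
8 | 4-{2,6-bis(benzyloxy)-3-[(2E)-3-(4-benzyloxyphenyl)prop-2-enoyl]-4-hydroxyphenoxy}benzaldehyde | O=Cc1ccc(Oc2c(OCc3ccccc3)cc(O)c(C(=O)/C=C/c3ccc(OCc4ccccc4)cc3)c2OCc2ccccc2)cc1 | intermediate
9 | bis-chalcone: (2E)-1-[2,4-bis(benzyloxy)-6-hydroxyphenyl]-3-[4-(2,6-bis(benzyloxy)-3-[(2E)-3-(4-benzyloxyphenyl)prop-2-enoyl]-4-hydroxyphenoxy)phenyl]prop-2-en-1-one | O=C(/C=C/c1ccc(Oc2c(OCc3ccccc3)cc(O)c(C(=O)/C=C/c3ccc(OCc4ccccc4)cc3)c2OCc2ccccc2)cc1)c1c(O)cc(OCc2ccccc2)cc1OCc1ccccc1 | intermediate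
10 | (2S)-5,7-bis(benzyloxy)-2-[4-(2,6-bis(benzyloxy)-3-[(2E)-3-(4-benzyloxyphenyl)prop-2-enoyl]-4-hydroxyphenoxy)phenyl]chroman-4-one (unit 1 closed, unit 2 still open; not isolated) | O=C1C[C@@H](c2ccc(Oc3c(OCc4ccccc4)cc(O)c(C(=O)/C=C/c4ccc(OCc5ccccc5)cc4)c3OCc3ccccc3)cc2)Oc2cc(OCc3ccccc3)cc(OCc3ccccc3)c21 | intermediate
11 | (2S)-5,7-bis(benzyloxy)-2-[4-(benzyloxy)phenyl]-6-(4-{(1E)-3-[2,4-bis(benzyloxy)-6-hydroxyphenyl]-3-oxoprop-1-en-1-yl}phenoxy)chroman-4-one (unit 2 closed, unit 1 still open; not isolated) | O=C(/C=C/c1ccc(Oc2c(OCc3ccccc3)cc3c(c2OCc2ccccc2)C(=O)C[C@@H](c2ccc(OCc4ccccc4)cc2)O3)cc1)c1c(O)cc(OCc2ccccc2)cc1OCc1ccccc1 | intermediate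
12 | (2S)-5,7-bis(benzyloxy)-2-[4-({(2S)-5,7-bis(benzyloxy)-2-[4-(benzyloxy)phenyl]-4-oxochroman-6-yl}oxy)phenyl]chroman-4-one | O=C1C[C@@H](c2ccc(Oc3c(OCc5ccccc5)cc4c(c3OCc6ccccc6)C(=O)C[C@@H](c7ccc(OCc8ccccc8)cc7)O4)cc2)Oc2cc(OCc3ccccc3)cc(OCc3ccccc3)c21 | intermediate
13 | (2S)-5,7-dihydroxy-2-[4-({(2S)-5,7-dihydroxy-2-(4-hydroxyphenyl)-4-oxochroman-6-yl}oxy)phenyl]chroman-4-one, (2S,2''S)-2,3,2'',3''-tetrahydrohinokiflavone | O=C1C[C@@H](c2ccc(Oc3c(O)cc4c(c3O)C(=O)C[C@@H](c3ccc(O)cc3)O4)cc2)Oc2cc(O)cc(O)c21 | target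

**Total step count:** 7.
**Longest linear sequence:** 7 (1 → 2 → 4 → 6 → 8 → 9 → 12 → 13). Compound 2 enters a second time at step 5.

**Three steps most likely to fail**

Step 6 (twofold catalytic closure). Unactivated enones turn over slowly, the reaction is reversible, and the S,R and R,S diastereomers with their remote centres may be hard to remove.
Fallback: set out from 9 and close both rings without stereocontrol (NaOAc, EtOH/THF, reflux) to the stereorandom penta-O-benzyl bisflavanone F1. Resolve its four stereoisomers on a preparative amylose tris(3,5-dimethylphenylcarbamate) phase. The 2S,2''S fraction is 12, where the route is rejoined. The three other fractions are re-opened with KOH to 9 and recycled.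

Step 2 (Elbs oxidation). Conversion is typically low, the dibenzyl ether dissolves poorly in aqueous base, and the para position is crowded.
Fallback: set out from 2 and replace the sulfate route with a quinone route. Teuber oxidation with Fremy's salt, (KSO3)2NO, in aq KH2PO4/acetone gives 2-acetyl-3,5-bis(benzyloxy)cyclohexa-2,5-diene-1,4-dione F2. This is reduced in the same work-up with aq Na2S2O4, and the route is rejoined at 4.

Step 4 (SNAr on a base-sensitive chalcone). A hindered phenoxide has to react at 90 °C, where retro-aldol scrambling, ring closure and aldol reaction of the product aldehyde can all interfere.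
Fallback: set out from 4 and make the diaryl ether before any enone exists.
- SNAr of 4 with 7 (K2CO3, DMF, 85 °C) gives 4-[3-acetyl-2,6-bis(benzyloxy)-4-hydroxyphenoxy]benzaldehyde F3.
- HC(OMe)3 with catalytic TsOH in MeOH masks the aldehyde as 1-{2,4-bis(benzyloxy)-3-[4-(dimethoxymethyl)phenoxy]-6-hydroxyphenyl}ethanone F4.
- Claisen–Schmidt condensation with 5 (KOH, EtOH/THF) gives the acetal chalcone (2E)-1-{2,4-bis(benzyloxy)-3-[4-(dimethoxymethyl)phenoxy]-6-hydroxyphenyl}-3-[4-(benzyloxy)phenyl]prop-2-en-1-one F5.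
- Dil. aq HCl/THF unmasks the aldehyde, and the route is rejoined at 8.

This detour also bypasses step 3.

**Further compounds**
F1 | step 6 | stereorandom 5,7-bis(benzyloxy)-2-[4-({5,7-bis(benzyloxy)-2-[4-(benzyloxy)phenyl]-4-oxochroman-6-yl}oxy)phenyl]chroman-4-one (mixture of the four stereoisomers) | O=C1CC(c2ccc(Oc3c(OCc5ccccc5)cc4c(c3OCc6ccccc6)C(=O)CC(c7ccc(OCc8ccccc8)cc7)O4)cc2)Oc2cc(OCc3ccccc3)cc(OCc3ccccc3)c21
F2 | step 2 | 2-acetyl-3,5-bis(benzyloxy)cyclohexa-2,5-diene-1,4-dione | CC(=O)C1=C(OCc2ccccc2)C(=O)C(OCc2ccccc2)=CC1=O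
F3 | step 4 | 4-[3-acetyl-2,6-bis(benzyloxy)-4-hydroxyphenoxy]benzaldehyde | CC(=O)c1c(O)cc(OCc2ccccc2)c(Oc2ccc(C=O)cc2)c1OCc1ccccc1
F4 | step 4 | 1-{2,4-bis(benzyloxy)-3-[4-(dimethoxymethyl)phenoxy]-6-hydroxyphenyl}ethanone | CC(=O)c1c(O)cc(OCc2ccccc2)c(Oc2ccc(C(OC)OC)cc2)c1OCc1ccccc1
F5 | step 4 | (2E)-1-{2,4-bis(benzyloxy)-3-[4-(dimethoxymethyl)phenoxy]-6-hydroxyphenyl}-3-[4-(benzyloxy)phenyl]prop-2-en-1-one | COC(OC)c1ccc(Oc2c(OCc3ccccc3)cc(O)c(C(=O)/C=C/c3ccc(OCc4ccccc4)cc3)c2OCc2ccccc2)cc1
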